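The numbering used is C1 for the carboxyl carbon, C3/C6 for the dioxane carbons, and C9=C10 for the exocyclic alkene on the octalin. The route rests on cutting C7–C8. C7 lies next to the peroxy-bearing quaternary C6, where an anion or radical would expel the O–O bond. C8 is the allylic terminus of C9=C10. The key step therefore unites C7 as a non-enolisable α-peroxy aldehyde with C8 as an allylic phosphorus ylide. One Wittig reaction joins the finished 1,2-dioxane acid, all three stereocentres in place, to the geometrically defined C14 octalin unit. Diimide then saturates C7=C8. The aldehyde is the remnant of the epoxy alcohol whose perhydrolysis sets C6.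

Key step: step 16

Remark on numbering: C11 and C12 are the CH2CH2 arm of the octalin. C13=C14 is the ring-fusion alkene. C18 is the CMe2 carbon. C19 is the ring CH2 between C10 and C14. In the target, C8 is cis to C19, which makes C9=C10 Z.

Remark on step 16: the semi-stabilised ylide is expected to give an E/Z mixture at C7=C8. Compound 24 is drawn as the E isomer, and both isomers give 25 in step 17.

Remark on step 8: the tartrate crotylboronate is treated as a reagent, made by the standard procedure from (E)-2-butene, triisopropyl borate and D-(−)-diisopropyl tartrate.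

**Octalin fragment (C8–C19)**

Step 1
Reactants: 1 6-methoxy-1-tetralone
Product: 2 6-methoxy-1,1-dimethyl-1,2,3,4-tetrahydronaphthalene
Conditions: TiCl4, Me2Zn, CH2Cl2, −40 °C to rt
Reagents that add atoms: dimethylzinc, C[Zn]C
Why: In this Reetz geminal dimethylation, Me2TiCl2 adds one methyl to the ketone, and the benzylic cation released on Ti–O ionisation, stabilised by the para methoxy group, takes up the second.

Step 2
Reactants: 2 6-methoxy-1,1-dimethyl-1,2,3,4-tetrahydronaphthalene
Product: 4 5,5-dimethyl-3,4,5,6,7,8-hexahydronaphthalen-2(1H)-one, via dihydroanisole enol ether 3 (not isolated)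
Conditions: Li, NH3(l), THF, t-BuOH, −78 to −33 °C; NH3 evaporated; then (CO2H)2, MeOH–H2O, rt
Reagents that add atoms: water, O
Why: Birch reduction of the anisole keeps the methoxy- and alkyl-bearing carbons sp2, and mild enol ether hydrolysis with oxalic acid should give the β,γ-enone with the tetrasubstituted C13=C14 alkene still unconjugated.

Step 3
Reactants: 4 5,5-dimethyl-3,4,5,6,7,8-hexahydronaphthalen-2(1H)-one
Product: 5 5,5-dimethyl-3,4,5,6,7,8-hexahydronaphthalen-2-yl trifluoromethanesulfonate (C10=C19–C14=C13 dienyl triflate)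
Conditions: KHMDS, THF, −78 °C; PhNTf2, −78 to 0 °C
Reagents that add atoms: N-phenylbis(trifluoromethanesulfonimide), O=S(=O)(N(c1ccccc1)S(=O)(=O)C(F)(F)F)C(F)(F)F
Why: In this enol triflate formation, the doubly activated C19–H between C=O and C13=C14 is removed first, so O-sulfonylation of the linear dienolate places the new alkene at C10=C19 and not at C10=C11.

Step 4
Reactants: 5 dienyl triflate
Product: 6 2-ethenyl-5,5-dimethyl-3,4,5,6,7,8-hexahydronaphthalene (triene C8=C9–C10=C19–C14=C13)
Conditions: CH2=CHSnBu3, Pd2(dba)3 (cat.), AsPh3 (cat.), LiCl, NMP, rt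
Reagents that add atoms: tributyl(vinyl)stannane, C=C[Sn](CCCC)(CCCC)CCCC
Why: Stille coupling of an alkenyl triflate runs under neutral conditions at room temperature, which suits the sensitive vinylcyclohexadiene and installs C9 and C8.

Step 5
Reactants: 6 triene
Product: 8 (Z)-2-[5,5-dimethyl-3,4,5,6,7,8-hexahydronaphthalen-2(1H)-ylidene]ethanol, via allylboronate 7 (not isolated)
Conditions: Ni(cod)2 (cat.), PCy3 (cat.), HBpin, toluene, rt; then NaOH, H2O2, THF, 0 °C
Reagents that add atoms: pinacolborane, CC1(C)OBOC1(C)C (boron and pinacolate of 7); hydrogen peroxide, OO (hydroxyl oxygen of 8)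
Why: In this nickel-catalysed 1,4-hydroboration of a 1,3-diene, Ni(0) should bind s-cis the only diene unit with an unsubstituted terminus (C8=C9–C10=C19) and deliver H to C19 and boron to C8, so the new C9=C10 alkene holds C8 and C19 cis, and stereoretentive oxidation gives the allylic alcohol.

Step 6
Reactants: 8 (Z)-allylic alcohol
Product: 10 {(Z)-2-[5,5-dimethyl-3,4,5,6,7,8-hexahydronaphthalen-2(1H)-ylidene]ethyl}triphenylphosphonium bromide, via allylic bromide 9 (not isolated)
Conditions: CBr4, PPh3, CH2Cl2, 0 °C; then PPh3, MeCN, rt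
Reagents that add atoms: carbon tetrabromide, BrC(Br)(Br)Br; triphenylphosphine, c1ccc(cc1)P(c1ccccc1)c1ccccc1
Why: Neutral Appel bromination followed by SN2 quaternisation at the primary carbon C8 avoids any free allyl cation, so the skipped diene and the C9=C10 geometry should be kept.

**Dioxane fragment (C1–C7)**

Step 7
Reactants: 11 geranyl acetate
Product: 12 (E)-3-methyl-6-oxohex-2-en-1-yl acetate
Conditions: O3 (1 equiv, Sudan Red end point), CH2Cl2, −78 °C; Me2S
Reagents that add atoms: ozone, [O-][O+]=O
Why: In this chemoselective ozonolysis, the electron-rich isopropylidene alkene reacts well before the alkene deactivated by the allylic acetate, which exposes C3 as an aldehyde.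

Step 8
Reactants: 12 (E)-3-methyl-6-oxohex-2-en-1-yl acetate
Product: 13 (2E,6S,7R)-6-hydroxy-3,7-dimethylnona-2,8-dien-1-yl acetate
Conditions: (S,S)-tartrate (E)-crotylboronate, 4 Å MS, toluene, −78 °C; aq NaHCO3
Reagents that add atoms: diisopropyl (4S,5S)-2-[(E)-but-2-en-1-yl]-1,3,2-dioxaborolane-4,5-dicarboxylate, C/C=C/CB1O[C@H](C(=O)OC(C)C)[C@H](O1)C(=O)OC(C)C
Why: In this Roush asymmetric crotylboration, the closed chair transition state turns the (E)-crotyl geometry into the anti C2/C3 relationship, the (S,S)-tartrate directs attack to the Re face of the aldehyde, and any minor enantiomer becomes a separable diastereomer after the second reagent-controlled step 11.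

Step 9
Reactants: 13 anti homoallylic alcohol
Product: 14 (2E,6S,7R)-3,7-dimethyl-6-(methylsulfonyloxy)nona-2,8-dien-1-yl acetate
Conditions: MsCl, Et3N, CH2Cl2, 0 °C
Reagents that add atoms: methanesulfonyl chloride, CS(=O)(=O)Cl
Why: Mesylation activates the C3 oxygen with retention, and the vinyl group as a masked carboxyl avoids the E1cB elimination that a β-sulfonyloxy ester would undergo.

Step 10
Reactants: 14 mesylate acetate
Product: 15 (3R,4S,7E)-9-hydroxy-3,7-dimethylnona-1,7-dien-4-yl methanesulfonate
Conditions: K2CO3 (cat.), MeOH, 0 °C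
Reagents that add atoms: none
Why: Base-catalysed transesterification removes the primary acetate under conditions too mild to displace or eliminate the secondary mesylate.

Step 11
Reactants: 15 allylic alcohol
Product: 16 (3R,4S)-6-[(2S,3S)-3-(hydroxymethyl)-2-methyloxiran-2-yl]-3-methylhex-1-en-4-yl methanesulfonate
Conditions: Ti(OiPr)4 (cat.), L-(+)-DET (cat.), t-BuOOH, 4 Å MS, CH2Cl2, −20 °C
Reagents that add atoms: tert-butyl hydroperoxide, CC(C)(C)OO
Why: Sharpless asymmetric epoxidation is reagent-controlled, L-(+)-tartrate gives the (2S,3S)-epoxide of this geraniol-type allylic alcohol (C7 S, C6 S), and the remote vinyl group is inert.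

Step 12
Reactants: 16 epoxy alcohol
Product: 17 (3R,4S,7R,8S)-7-hydroperoxy-8,9-dihydroxy-3,7-dimethylnon-1-en-4-yl methanesulfonate
Conditions: H2O2 (anhydrous, Et2O), H3PMo12O40 (cat.), rt
Reagents that add atoms: hydrogen peroxide, OO
Why: In this molybdenum-catalysed perhydrolysis of an epoxide, H2O2 should open the activated oxirane at the tertiary carbon from the rear in a borderline SN2 process, so the C6–OO bond forms with inversion (6S to 6R) while C7 keeps its oxygen.

Step 13
Reactants: 17 hydroperoxy diol mesylate
Product: 18 (1S)-1-{(3R,6R)-6-[(2R)-but-3-en-2-yl]-3-methyl-1,2-dioxan-3-yl}ethane-1,2-diol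
Conditions: Cs2CO3, DMF, 0 °C to rt
Reagents that add atoms: none
Why: In this intramolecular alkylation of a hydroperoxide (6-exo-tet SN2), carbonate deprotonates only the hydroperoxide, whose α-effect anion displaces the C3 mesylate with inversion, which sets C3 as R, syn to the C2 methyl and trans to C7 across the ring.

Step 14
Reactants: 18 dioxane diol
Product: 20 (2S)-2-{(3R,6R)-6-[(1S)-1,2-dihydroxyethyl]-6-methyl-1,2-dioxan-3-yl}propanoic acid, via aldehyde 19 (not isolated)
Conditions: O3, acetone–H2O (19:1), 0 °C; then NaClO2, NaH2PO4, t-BuOH–H2O, rt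
Reagents that add atoms: ozone, [O-][O+]=O; sodium chlorite, [Na+].[O-]Cl=O
Why: Ozonolysis in wet acetone gives the aldehyde directly, and buffered Pinnick-type chlorite oxidation in the same pot converts it to the acid before the β-peroxy aldehyde can epimerise at C2 or eliminate, with both oxidants leaving the dialkyl peroxide untouched.

Step 15
Reactants: 20 dihydroxy acid
Product: 21 (2S)-2-[(3R,6R)-6-formyl-6-methyl-1,2-dioxan-3-yl]propanoic acid
Conditions: NaIO4, THF–H2O, 0 °C
Reagents that add atoms: none
Why: Malaprade glycol cleavage removes C8 of the terpene as formaldehyde and leaves C7 as an aldehyde on the quaternary, non-epimerisable C6.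

**Union and completion**

Step 16
Reactants: 10 allylic phosphonium bromide; 21 formyl dioxane acid
Product: 24 (2S)-2-[(3R,6R)-6-{(1E,3Z)-3-[5,5-dimethyl-3,4,5,6,7,8-hexahydronaphthalen-2(1H)-ylidene]prop-1-en-1-yl}-6-methyl-1,2-dioxan-3-yl]propanoic acid, via ylide 22 (not isolated), via sodium carboxylate 23 (not isolated)
Conditions: 10, NaHMDS, THF, −78 °C; 21 pre-treated with NaHMDS (1 equiv), THF, −78 °C, added by cannula; −78 to 0 °C; aq HCl (pH 3)
Reagents that add atoms: sodium bis(trimethylsilyl)amide, C[Si](C)(C)[N-][Si](C)(C)C.[Na+] (sodium of 23 only)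
Why: In this Wittig olefination the semi-stabilised allylic ylide 22 adds through its α-carbon C8 to the formyl carbon C7 of 23, and the oxaphosphetane collapses to the C7=C8 alkene and Ph3P=O, so the C7–C8 bond is made in the fragment union itself. The closest known reaction type is the Wittig reaction of allylic triphenylphosphonium ylides with α-oxygenated, α-quaternary aldehydes, including aldehydes that carry dialkyl peroxides. No ring is closed and no stereocentre is created, and the E/Z outcome at C7=C8 is irrelevant because step 17 removes this alkene. The step needs α- over γ-attack of the ylide (the γ-carbon C10 is fully substituted), retention of the C9=C10 geometry (the ylide is made and consumed at low temperature) and attack at C=O rather than at O–O or C3–H. The last point is secured because the aldehyde is the most electrophilic site, it cannot enolise since C6 is quaternary, and the carboxylate protects C2–H against deprotonation and retro-oxa-Michael ring opening.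

Step 17
Reactants: 24 diene acid
Product: 25 (2S)-2-[(3R,6S)-6-{(3Z)-3-[5,5-dimethyl-3,4,5,6,7,8-hexahydronaphthalen-2(1H)-ylidene]propyl}-6-methyl-1,2-dioxan-3-yl]propanoic acid (target)
Conditions: KO2CN=NCO2K, AcOH, MeOH–CH2Cl2, 0 °C to rt, added in portions with monitoring
Reagents that add atoms: none
Why: Diimide reduction transfers H2 concertedly and is inert to O–O bonds, and it should reduce the 1,2-disubstituted C7=C8 alkene much faster than the trisubstituted C9=C10 and tetrasubstituted C13=C14 alkenes.

**Compound list**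

1 | 6-methoxy-1-tetralone | COc1ccc2c(c1)CCCC2=O | starting material
2 | 6-methoxy-1,1-dimethyl-1,2,3,4-tetrahydronaphthalene | COc1ccc2c(c1)CCCC2(C)C | intermediate
3 | 6-methoxy-1,1-dimethyl-1,2,3,4,5,8-hexahydronaphthalene | COC1=CCC2=C(C1)CCCC2(C)C | intermediate
4 | 5,5-dimethyl-3,4,5,6,7,8-hexahydronaphthalen-2(1H)-one | O=C1CCC2=C(C1)CCCC2(C)C | intermediate
5 | 5,5-dimethyl-3,4,5,6,7,8-hexahydronaphthalen-2-yl trifluoromethanesulfonate | O=S(=O)(OC1=CC2=C(CC1)C(C)(C)CCC2)C(F)(F)F | intermediate
6 | 2-ethenyl-5,5-dimethyl-3,4,5,6,7,8-hexahydronaphthalene | C=CC1=CC2=C(CC1)C(C)(C)CCC2 | intermediate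
7 | (Z)-allylboronic acid pinacol ester | CC1(C)OB(C/C=C2/CCC3=C(CCCC3(C)C)C2)OC1(C)C | intermediate
8 | (Z)-2-[5,5-dimethyl-3,4,5,6,7,8-hexahydronaphthalen-2(1H)-ylidene]ethanol | OC/C=C1/CCC2=C(CCCC2(C)C)C1 | intermediate
9 | (Z)-allylic bromide | BrC/C=C1/CCC2=C(CCCC2(C)C)C1 | intermediate
10 | (Z)-allylic triphenylphosphonium bromide | [Br-].C(/C=C1/CCC2=C(CCCC2(C)C)C1)[P+](c1ccccc1)(c1ccccc1)c1ccccc1 | intermediate
11 | geranyl acetate | CC(C)=CCC/C(C)=C/COC(C)=O | starting material
12 | (E)-3-methyl-6-oxohex-2-en-1-yl acetate | O=CCC/C(C)=C/COC(C)=O | intermediate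
13 | (2E,6S,7R)-6-hydroxy-3,7-dimethylnona-2,8-dien-1-yl acetate | C[C@H](C=C)[C@@H](O)CC/C(C)=C/COC(C)=O | intermediate
14 | (2E,6S,7R)-3,7-dimethyl-6-(methylsulfonyloxy)nona-2,8-dien-1-yl acetate | C[C@H](C=C)[C@@H](OS(C)(=O)=O)CC/C(C)=C/COC(C)=O | intermediate
15 | (3R,4S,7E)-9-hydroxy-3,7-dimethylnona-1,7-dien-4-yl methanesulfonate | C[C@H](C=C)[C@@H](OS(C)(=O)=O)CC/C(C)=C/CO | intermediate
16 | (3R,4S)-6-[(2S,3S)-3-(hydroxymethyl)-2-methyloxiran-2-yl]-3-methylhex-1-en-4-yl methanesulfonate | C[C@H](C=C)[C@@H](OS(C)(=O)=O)CC[C@]1(C)O[C@H]1CO | intermediate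
17 | (3R,4S,7R,8S)-7-hydroperoxy-8,9-dihydroxy-3,7-dimethylnon-1-en-4-yl methanesulfonate | C[C@H](C=C)[C@@H](OS(C)(=O)=O)CC[C@](C)([C@@H](O)CO)OO | intermediate
18 | (1S)-1-{(3R,6R)-6-[(2R)-but-3-en-2-yl]-3-methyl-1,2-dioxan-3-yl}ethane-1,2-diol | C[C@H](C=C)[C@H]1CC[C@](C)([C@@H](O)CO)OO1 | intermediate
19 | (2S)-2-{(3R,6R)-6-[(1S)-1,2-dihydroxyethyl]-6-methyl-1,2-dioxan-3-yl}propanal | C[C@H](C=O)[C@H]1CC[C@](C)([C@@H](O)CO)OO1 | intermediate
20 | (2S)-2-{(3R,6R)-6-[(1S)-1,2-dihydroxyethyl]-6-methyl-1,2-dioxan-3-yl}propanoic acid | C[C@H](C(=O)O)[C@H]1CC[C@](C)([C@@H](O)CO)OO1 | intermediate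
21 | (2S)-2-[(3R,6R)-6-formyl-6-methyl-1,2-dioxan-3-yl]propanoic acid | C[C@H](C(=O)O)[C@H]1CC[C@](C)(C=O)OO1 | intermediate
22 | (Z)-allylidene triphenylphosphorane (ylide of 10) | [CH-](/C=C1/CCC2=C(CCCC2(C)C)C1)[P+](c1ccccc1)(c1ccccc1)c1ccccc1 | intermediate
23 | sodium salt of 21 | C[C@H](C(=O)[O-])[C@H]1CC[C@](C)(C=O)OO1.[Na+] | intermediate
24 | (7E,9Z)-diene acid | C[C@H](C(=O)O)[C@H]1CC[C@](C)(/C=C/C=C2/CCC3=C(CCCC3(C)C)C2)OO1 | intermediate
25 | CNP0223199.1 | C[C@H](C(=O)O)[C@H]1CC[C@](C)(CC/C=C2/CCC3=C(CCCC3(C)C)C2)OO1 | target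

Total step count: 17. Longest linear sequence: 11 steps (steps 7 to 17).

**Steps most likely to fail**

Step 16 (key step). The base may open the dioxane, either by deprotonation at C3–H or by attack of the phosphorus ylide on the O–O bond. The C9=C10 geometry may also erode through the delocalised allyl ylide. The fallback is a phosphorus-free Julia–Kocienski olefination under Barbier conditions. It sets out from 8 and 21 and returns to the route at 24. Mitsunobu reaction of 8 with 1-phenyl-1H-tetrazole-5-thiol gives the allylic tetrazolyl sulfide F1. Ammonium molybdate/H2O2 oxidises it to the allylic tetrazolyl sulfone F2. KHMDS is then added at −78 °C to a premixed solution of F2 and 21, so that the sulfonyl anion is trapped by the aldehyde as it forms. Smiles rearrangement and loss of SO2 and phenyltetrazolone give 24.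

Step 5. Site selectivity may be poor, with the nickel hydride engaging the ring diene C10=C19–C14=C13 or adding in a 1,6-sense. Syn/anti isomerisation of the allylnickel intermediate may also erode the alkene geometry. The fallback gives up catalytic stereocontrol for a short classical sequence with physical separation. It sets out from 4 and returns at 10. CeCl3-promoted addition of vinylmagnesium bromide to 4 gives the tertiary vinyl carbinol F3. Ph3P·HBr converts F3 with allylic transposition into the primary phosphonium salts, 10 together with its E-configured phosphonium isomer F4, and 10 is taken out by fractional crystallisation.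

Step 12. Partial ionisation at C6 may cause loss of configuration. Competing attack at C7 and acid-induced fragmentation of the β-hydroxy hydroperoxide are also possible. The fallback reverses the order of the two C–O bond formations so that the tertiary centre is attacked intramolecularly. It sets out from 16 and returns at 18. The cesium salt of 2-methoxyprop-2-yl hydroperoxide displaces the C3 mesylate of 16 with inversion to give the peroxyketal epoxide F5. Mild acid (PPTS, MeOH) unmasks the hydroperoxy epoxide F6. Under camphorsulfonic acid catalysis, F6 closes in a 6-exo mode on the tertiary epoxide carbon C6 with inversion to give 18.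

**Further compounds**

F1 | step 16 | 5-{(Z)-2-[5,5-dimethyl-3,4,5,6,7,8-hexahydronaphthalen-2(1H)-ylidene]ethylsulfanyl}-1-phenyl-1H-tetrazole | C(/C=C1/CCC2=C(CCCC2(C)C)C1)Sc1nnnn1-c1ccccc1
F2 | step 16 | 5-{(Z)-2-[5,5-dimethyl-3,4,5,6,7,8-hexahydronaphthalen-2(1H)-ylidene]ethylsulfonyl}-1-phenyl-1H-tetrazole | C(/C=C1/CCC2=C(CCCC2(C)C)C1)S(=O)(=O)c1nnnn1-c1ccccc1
F3 | step 5 | 2-ethenyl-5,5-dimethyl-1,2,3,4,5,6,7,8-octahydronaphthalen-2-ol (racemic) | C=CC1(O)CCC2=C(CCCC2(C)C)C1
F4 | step 5 | (E)-isomer of phosphonium bromide 10 | [Br-].C(/C=C1\CCC2=C(CCCC2(C)C)C1)[P+](c1ccccc1)(c1ccccc1)c1ccccc1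
F5 | step 12 | {(2S,3S)-3-[(3R,4R)-3-(2-methoxypropan-2-ylperoxy)-4-methylhex-5-en-1-yl]-3-methyloxiran-2-yl}methanol | C[C@H](C=C)[C@H](OOC(C)(C)OC)CC[C@]1(C)O[C@H]1CO
F6 | step 12 | {(2S,3S)-3-[(3R,4R)-3-hydroperoxy-4-methylhex-5-en-1-yl]-3-methyloxiran-2-yl}methanol | C[C@H](C=C)[C@H](OO)CC[C@]1(C)O[C@H]1CO
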